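**Assumption:** the target has no stereocentre or other stereogenic element, so "single enantiomer" reduces to the constitution shown. The only stereodescriptors in the route are alkene and hydrazone geometries of intermediates, which disappear on indolization.

**Retrosynthetic overview**
1. The aryl–indole bonds are not made by cross-coupling or by indole addition to a quinone; both pyrrole rings are built onto the finished hexasubstituted benzene by Fischer indolization (C3–C3a and N1–C2 bonds).
2. Target ⇐ 5-bromo bis-indole 16 by a late, linear-selective prenyl Suzuki–Miyaura coupling, so the acid-sensitive prenyl group never sees the Fischer conditions.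
3. Each indole ⇐ a masked arylacetaldehyde arm (2-ethoxyvinyl) on the central ring plus an arylhydrazine; the arms are put on one at a time from 1,4-dibromo-2,3,5,6-tetramethoxybenzene, which removes the symmetry problem.
4. Ring order: central benzene bought intact (1,2,4,5-tetramethoxybenzene) → unsubstituted indole (step 3) → 5-bromoindole (step 5) → prenylation (step 6). No protecting groups are used.

**Route**

Step 1
Reactants: 1 1,2,4,5-tetramethoxybenzene
Product: 2 1,4-dibromo-2,3,5,6-tetramethoxybenzene
Conditions: Br2 (2.2 equiv), CH2Cl2, 0 °C → rt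
Reagents that add atoms: bromine, BrBr
Why: Twofold electrophilic aromatic bromination, in which the only two ring C–H positions are each flanked by two methoxy groups and strongly activated, so the regiochemistry is unambiguous and no stereocentre is formed.

Step 2
Reactants: 2 1,4-dibromo-2,3,5,6-tetramethoxybenzene; 3 (Z)-1-bromo-2-ethoxyethene
Product: 6 1-bromo-4-[(Z)-2-ethoxyethenyl]-2,3,5,6-tetramethoxybenzene, via aryllithium 4 (not isolated), via arylzinc chloride 5 (not isolated)
Conditions: n-BuLi (1.0 equiv), THF, −78 °C; ZnCl2 (1.1 equiv), −78 °C → rt; then 3 (1.2 equiv), Pd(PPh3)4 (3 mol%), 45 °C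
Reagents that add atoms: none
Why: Bromine–lithium exchange stops after one exchange because a second would put two carbanions on one ring, and after transmetalation to zinc a Negishi coupling joins the aryl group to the vinyl bromide, which adds to zerovalent palladium far faster than the hindered electron-rich aryl bromide and couples with retention of the Z geometry.

Step 3
Reactants: 6 1-bromo-4-[(Z)-2-ethoxyethenyl]-2,3,5,6-tetramethoxybenzene; 7 phenylhydrazine hydrochloride
Product: 10 3-(4-bromo-2,3,5,6-tetramethoxyphenyl)-1H-indole, via arylacetaldehyde 8 (not isolated), via phenylhydrazone 9 (not isolated)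
Conditions: 7 (1.1 equiv), 4% aq. H2SO4/1,4-dioxane (1:1), 90 °C
Reagents that add atoms: none
Why: Fischer indole synthesis, in which aqueous acid unmasks the enol ether to the arylacetaldehyde, the hydrazone tautomerises to the ene-hydrazine and [3,3]-sigmatropic rearrangement, cyclisation and loss of ammonia make the benzylic carbon C3, so the tetramethoxyaryl group ends up as the 3-substituent and no stereocentre is formed.

Step 4
Reactants: 10 3-(4-bromo-2,3,5,6-tetramethoxyphenyl)-1H-indole; 11 2-[(E)-2-ethoxyethenyl]-4,4,5,5-tetramethyl-1,3,2-dioxaborolane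
Product: 12 3-{4-[(E)-2-ethoxyethenyl]-2,3,5,6-tetramethoxyphenyl}-1H-indole
Conditions: 11 (1.5 equiv), Pd(OAc)2 (5 mol%), SPhos (10 mol%), K3PO4 (3 equiv), 1,4-dioxane/H2O (5:1), 90 °C
Reagents that add atoms: none
Why: Suzuki–Miyaura coupling, for which the bulky electron-rich biarylphosphine enables oxidative addition and reductive elimination at the di-ortho-methoxy aryl bromide, tolerates the free indole N–H and transfers the alkenyl group with retention of the E geometry.

Step 5
Reactants: 12 3-{4-[(E)-2-ethoxyethenyl]-2,3,5,6-tetramethoxyphenyl}-1H-indole; 13 (4-bromophenyl)hydrazine hydrochloride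
Product: 16 5-bromo-3-[4-(1H-indol-3-yl)-2,3,5,6-tetramethoxyphenyl]-1H-indole, via arylacetaldehyde 14 (not isolated), via hydrazone 15 (not isolated)
Conditions: 13 (1.1 equiv), 4% aq. H2SO4/1,4-dioxane (1:1), 90 °C
Reagents that add atoms: none
Why: Second Fischer indole synthesis, in which the para-bromo hydrazine can only give the 5-bromoindole (both ortho positions are equivalent) and the first indole, blocked at C3 by a bulky aryl group, survives hot dilute acid; no stereocentre is formed.

Step 6
Reactants: 16 5-bromo-3-[4-(1H-indol-3-yl)-2,3,5,6-tetramethoxyphenyl]-1H-indole; 17 4,4,5,5-tetramethyl-2-(3-methylbut-2-en-1-yl)-1,3,2-dioxaborolane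
Product: 18 3-[4-(1H-indol-3-yl)-2,3,5,6-tetramethoxyphenyl]-5-(3-methylbut-2-en-1-yl)-1H-indole
Conditions: 17 (2 equiv), PdCl2(IPent)(3-chloropyridine) (3 mol%), 5 M aq. KOH (4 equiv), THF, 70 °C; IPent = 1,3-bis[2,6-di(pentan-3-yl)phenyl]imidazol-2-ylidene
Reagents that add atoms: none
Why: Allyl–aryl Suzuki–Miyaura coupling at the only C–Br bond, in which the very bulky N-heterocyclic carbene ligand steers reductive elimination to the boron-bearing α-carbon and so gives the linear prenyl group; the trisubstituted alkene has two identical methyl groups, so no geometry or stereocentre is at stake.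

**Compound list**
1 | 1,2,4,5-tetramethoxybenzene | COc1cc(OC)c(OC)cc1OC | starting material
2 | 1,4-dibromo-2,3,5,6-tetramethoxybenzene | COc1c(Br)c(OC)c(OC)c(Br)c1OC | intermediate
3 | (Z)-1-bromo-2-ethoxyethene | CCO/C=C\Br | starting material
4 | (4-bromo-2,3,5,6-tetramethoxyphenyl)lithium | [Li]c1c(OC)c(OC)c(Br)c(OC)c1OC | intermediate
5 | (4-bromo-2,3,5,6-tetramethoxyphenyl)zinc chloride | Cl[Zn]c1c(OC)c(OC)c(Br)c(OC)c1OC | intermediate
6 | 1-bromo-4-[(Z)-2-ethoxyethenyl]-2,3,5,6-tetramethoxybenzene | CCO/C=C\c1c(OC)c(OC)c(Br)c(OC)c1OC | intermediate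
7 | phenylhydrazine hydrochloride | Cl.NNc1ccccc1 | starting material
8 | 2-(4-bromo-2,3,5,6-tetramethoxyphenyl)acetaldehyde | O=CCc1c(OC)c(OC)c(Br)c(OC)c1OC | intermediate
9 | (E)-phenylhydrazone of 2-(4-bromo-2,3,5,6-tetramethoxyphenyl)acetaldehyde | COc1c(Br)c(OC)c(OC)c(C/C=N/Nc2ccccc2)c1OC | intermediate
10 | 3-(4-bromo-2,3,5,6-tetramethoxyphenyl)-1H-indole | COc1c(Br)c(OC)c(OC)c(-c2c[nH]c3ccccc23)c1OC | intermediate
11 | 2-[(E)-2-ethoxyethenyl]-4,4,5,5-tetramethyl-1,3,2-dioxaborolane | CCO/C=C/B1OC(C)(C)C(C)(C)O1 | starting material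
12 | 3-{4-[(E)-2-ethoxyethenyl]-2,3,5,6-tetramethoxyphenyl}-1H-indole | CCO/C=C/c1c(OC)c(OC)c(-c2c[nH]c3ccccc23)c(OC)c1OC | intermediate
13 | (4-bromophenyl)hydrazine hydrochloride | Cl.NNc1ccc(Br)cc1 | starting material
14 | 2-[4-(1H-indol-3-yl)-2,3,5,6-tetramethoxyphenyl]acetaldehyde | O=CCc1c(OC)c(OC)c(-c2c[nH]c3ccccc23)c(OC)c1OC | intermediate
15 | (E)-(4-bromophenyl)hydrazone of 2-[4-(1H-indol-3-yl)-2,3,5,6-tetramethoxyphenyl]acetaldehyde | COc1c(C/C=N/Nc2ccc(Br)cc2)c(OC)c(OC)c(-c2c[nH]c3ccccc23)c1OC | intermediate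
16 | 5-bromo-3-[4-(1H-indol-3-yl)-2,3,5,6-tetramethoxyphenyl]-1H-indole | COc1c(OC)c(-c2c[nH]c3ccc(Br)cc23)c(OC)c(OC)c1-c1c[nH]c2ccccc12 | intermediate
17 | 4,4,5,5-tetramethyl-2-(3-methylbut-2-en-1-yl)-1,3,2-dioxaborolane | CC(C)=CCB1OC(C)(C)C(C)(C)O1 | starting material
18 | 3-[4-(1H-indol-3-yl)-2,3,5,6-tetramethoxyphenyl]-5-(3-methylbut-2-en-1-yl)-1H-indole | COc1c(OC)c(-c2c[nH]c3ccc(CC=C(C)C)cc23)c(OC)c(OC)c1-c1c[nH]c2ccccc12 | target

**Totals**
Total step count: 6. Longest linear sequence: 6 steps (1 → 2 → 6 → 10 → 12 → 16 → 18); all other inputs are purchased.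

**Three steps most likely to fail, with fallbacks**

Step 2, the one-pot exchange, zincation and Negishi coupling. The hindered arylzinc may transmetalate slowly, and the β-ethoxyvinyl bromide is an electron-rich partner. The fallback sets out from 2 and comes back to the route at 10. The same mono bromine–lithium exchange (n-BuLi, THF, −78 °C) is quenched with DMF to give 4-bromo-2,3,5,6-tetramethoxybenzaldehyde F1. A Wittig methoxymethylenation (Ph3PCH2OMe chloride, KOt-Bu, THF, 0 °C) then gives 1-bromo-2,3,5,6-tetramethoxy-4-(2-methoxyethenyl)benzene F2 as an E/Z mixture. Both isomers hydrolyse to aldehyde 8 under the conditions of step 3, and the Fischer reaction with 7 delivers 10. This costs one extra step but uses only carbonyl chemistry.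

Step 5, the second Fischer indolization. The [3,3] shift has to form a bond at a benzylic carbon carrying a di-ortho-substituted aryl group. The protonated ene-hydrazine can instead undergo N–N heterolysis, and the free 3-arylindole already present could be attacked at C2 by the aldehyde. The fallback sets out from 10 and comes back at 16, replacing steps 4 and 5 by a Larock heteroannulation. Sonogashira coupling of 10 with trimethylsilylacetylene (PdCl2(PhCN)2, P(t-Bu)3, CuI, i-Pr2NH, 1,4-dioxane, 50 °C) gives 3-{2,3,5,6-tetramethoxy-4-[(trimethylsilyl)ethynyl]phenyl}-1H-indole F3. Larock annulation of F3 with 4-bromo-2-iodoaniline (Pd(OAc)2, LiCl, Na2CO3, DMF, 100 °C) reacts at the C–I bond only; the silyl group goes to C2 and the aryl group to C3, giving 5-bromo-3-[4-(1H-indol-3-yl)-2,3,5,6-tetramethoxyphenyl]-2-(trimethylsilyl)-1H-indole F4. Protodesilylation with CF3CO2H in CH2Cl2 at 0 °C → rt gives 16.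

Step 6, the late prenylation. The risks are α/γ regioselectivity (linear against reverse prenyl) and catalyst inhibition by two free N–H groups. The fallback sets out from 16 and comes back at 18 with the polarity of the coupling reversed. Miyaura borylation of 16 (B2pin2, PdCl2(dppf), KOAc, 1,4-dioxane, 90 °C) gives 3-[4-(1H-indol-3-yl)-2,3,5,6-tetramethoxyphenyl]-5-(4,4,5,5-tetramethyl-1,3,2-dioxaborolan-2-yl)-1H-indole F5. F5 is then coupled with 1-bromo-3-methylbut-2-ene (Pd(PPh3)4, K2CO3, THF/H2O, 60 °C). The aryl group is delivered to the unsubstituted terminus of the π-prenyl complex of divalent palladium, which gives the linear prenyl arene 18.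

**Further compounds**
F1 | step 2 | 4-bromo-2,3,5,6-tetramethoxybenzaldehyde | COc1c(Br)c(OC)c(OC)c(C=O)c1OC
F2 | step 2 | 1-bromo-2,3,5,6-tetramethoxy-4-(2-methoxyethenyl)benzene (E/Z mixture) | COC=Cc1c(OC)c(OC)c(Br)c(OC)c1OC
F3 | step 5 | 3-{2,3,5,6-tetramethoxy-4-[(trimethylsilyl)ethynyl]phenyl}-1H-indole | COc1c(C#C[Si](C)(C)C)c(OC)c(OC)c(-c2c[nH]c3ccccc23)c1OC
F4 | step 5 | 5-bromo-3-[4-(1H-indol-3-yl)-2,3,5,6-tetramethoxyphenyl]-2-(trimethylsilyl)-1H-indole | COc1c(OC)c(-c2c([Si](C)(C)C)[nH]c3ccc(Br)cc23)c(OC)c(OC)c1-c1c[nH]c2ccccc12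
F5 | step 6 | 3-[4-(1H-indol-3-yl)-2,3,5,6-tetramethoxyphenyl]-5-(4,4,5,5-tetramethyl-1,3,2-dioxaborolan-2-yl)-1H-indole | COc1c(OC)c(-c2c[nH]c3ccc(B4OC(C)(C)C(C)(C)O4)cc23)c(OC)c(OC)c1-c1c[nH]c2ccccc12
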